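**Remark (assumption):** atrovirinone has no stereocentre and no stereogenic alkene (both prenyl alkenes end in CMe2), so the target is a single achiral compound. The only stereochemical elements in the route are the alkene geometry of the alkenyl fragment and two transient racemic centres that are erased.

## Retrosynthetic overview

1. Atrovirinone ⇐ its bis-TBS ether by final desilylation; the benzoate ring is bought (methyl 2,4,6-trihydroxybenzoate) and never built.
2. Quinone ring ⇐ 4→6 ring expansion of a 4-alkenyl-4-hydroxycyclobutenone (4π opening, 6π closure, enolization, Ag2O). Four ring carbons (C–OAr, C–OMe, both C=O) come from squaric acid and the two prenyl-bearing carbons from an alkene. This is the only ring formed in the route.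
3. Cyclobutenone ⇐ aryl methyl squarate + 1,2-diprenylvinyllithium; the latter from symmetrical diprenylacetylene (acetylene + 2 prenyl bromide) by hydrozirconation–iodination.
4. Aryl methyl squarate ⇐ squaric acid → dichloride → methyl ester chloride, then addition–elimination by the one free, ester-chelated phenol of bis-silylated methyl 2,4,6-trihydroxybenzoate.
5. Enabling feature: the strained cyclobutenone σ-bond between the ring C=O carbon and the carbinol carbon. That carbinol carbon carries an OH (rotates outward) and a vinyl group (rotates inward, so its CH terminus reaches the ketene carbon). Prenyl/prenyl on the alkene and OMe/OAr on the ring C=C make regiochemistry irrelevant.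

Key step: step 8

## Route

Step 1
Reactants: 1 squaric acid
Product: 2 squaryl dichloride (3,4-dichlorocyclobut-3-ene-1,2-dione)
Conditions: (COCl)2 (2.2 equiv), cat. DMF, ClCH2CH2Cl, 50 °C
Reagents that add atoms: oxalyl chloride, ClC(=O)C(=O)Cl
Why: Vilsmeier-type activation (oxalyl chloride/DMF) converts both vinylogous acid OH groups into vinylogous acid chlorides, a standard acid chloride formation.

Step 2
Reactants: 2 squaryl dichloride
Product: 3 3-chloro-4-methoxycyclobut-3-ene-1,2-dione
Conditions: MeOH (1.0 equiv), Et2O, 0 °C → rt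
Reagents that add atoms: methanol, CO
Why: Vinylogous acyl substitution (addition–elimination) replaces one chloride, and the new methoxy donor deactivates the remaining C–Cl so one equivalent of methanol should stop at the ester chloride.

Step 3
Reactants: 4 methyl 2,4,6-trihydroxybenzoate
Product: 5 methyl 2,4-bis[(tert-butyldimethylsilyl)oxy]-6-hydroxybenzoate
Conditions: TBSCl (2.1 equiv), imidazole, CH2Cl2/DMF, 0 °C
Reagents that add atoms: tert-butyldimethylsilyl chloride, CC(C)(C)[Si](C)(C)Cl
Why: Phenol silylation takes the 4-OH and one ortho OH, while the last ortho OH stays locked in the hydrogen bond to the ester carbonyl and should remain free (chelation-controlled selective protection).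

Step 4
Reactants: 3 3-chloro-4-methoxycyclobut-3-ene-1,2-dione; 5 methyl 2,4-bis[(tert-butyldimethylsilyl)oxy]-6-hydroxybenzoate
Product: 6 methyl 2,4-bis[(tert-butyldimethylsilyl)oxy]-6-[(2-methoxy-3,4-dioxocyclobut-1-en-1-yl)oxy]benzoate (aryl methyl squarate)
Conditions: i-Pr2NEt, CH2Cl2, −20 °C → rt
Reagents that add atoms: none
Why: Vinylogous acyl substitution (addition–elimination) of the phenol on the C–Cl carbon forms the aryl–O–C bond, and chloride leaves far more readily than methoxide so only the C–Cl position should react.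

Step 5
Reactants: 7 acetylene; 8 prenyl bromide (1-bromo-3-methylbut-2-ene, 2 equiv)
Product: 10 2,9-dimethyldeca-2,8-dien-5-yne (diprenylacetylene), via bis(bromomagnesio)acetylene 9 (not isolated)
Conditions: EtMgBr (2.0 equiv), THF, 50 °C; then CuCl (10 mol%), 8 (2.1 equiv), THF, 50 °C
Reagents that add atoms: none
Why: Copper(I)-catalysed allylation of the acetylene bis-Grignard reagent should proceed by SN2 attack at the unhindered CH2 of prenyl bromide on both termini, giving the symmetrical skipped dienyne.

Step 6
Reactants: 10 2,9-dimethyldeca-2,8-dien-5-yne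
Product: 12 (5E)-5-iodo-2,9-dimethyldeca-2,5,8-triene, via alkenylzirconocene chloride 11 (not isolated)
Conditions: Cp2Zr(H)Cl (1.1 equiv), THF, rt, dark; then I2 (1.1 equiv), 0 °C
Reagents that add atoms: iodine, II
Why: Schwartz hydrozirconation adds H–Zr syn to the alkyne (one regioisomer because the alkyne is symmetrical; the trisubstituted alkenes are inert at rt), and iodinolysis with retention fixes the geometry with I cis to the vinylic H and the two prenyl groups cis.

Step 7
Reactants: 12 (5E)-5-iodo-2,9-dimethyldeca-2,5,8-triene; 6 aryl methyl squarate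
Product: 14 racemic methyl 2,4-bis[(tert-butyldimethylsilyl)oxy]-6-({3-[(5E)-2,9-dimethyldeca-2,5,8-trien-5-yl]-3-hydroxy-2-methoxy-4-oxocyclobut-1-en-1-yl}oxy)benzoate, via alkenyllithium 13 (not isolated)
Conditions: 12 (1.15 equiv), t-BuLi (2.3 equiv), Et2O, −78 °C; then 6, THF, −78 °C; sat. aq NH4Cl, −78 → 0 °C
Reagents that add atoms: none
Why: Iodine–lithium exchange proceeds with retention of alkene geometry and the alkenyllithium should undergo 1,2-addition at −78 °C to the squarate carbonyl vinylogous to the weaker aryloxy donor (much more electrophilic than the di-ortho-substituted benzoate), giving a racemic carbinol whose centre is erased in step 8, while a regioisomeric adduct from the other ring carbonyl would converge on the same quinone.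

Step 8
Reactants: 14 racemic 4-alkenyl-4-hydroxycyclobutenone
Product: 18 methyl 2,4-bis[(tert-butyldimethylsilyl)oxy]-6-{[2-methoxy-4,5-bis(3-methylbut-2-en-1-yl)-3,6-dioxocyclohexa-1,4-dien-1-yl]oxy}benzoate, via dienylketene 15 (not isolated), via cyclohexa-2,4-dienone 16 (not isolated), via hydroquinone 17 (not isolated)
Conditions: PhMe (0.01 M, degassed), 110 °C; cool to rt; then Ag2O, Na2SO4, rt
Reagents that add atoms: none
Why: Heating cleaves the bond between the ring carbonyl carbon and the carbinol carbon by thermal conrotatory 4π-electrocyclic opening to dienylketene 15, which closes by thermal disrotatory 6π-electrocyclization (new bond between the ketene carbon and the CH terminus of the alkene) to cyclohexa-2,4-dienone 16; enolization gives hydroquinone 17, which Ag2O oxidizes in the same flask to the quinone. The closest known reaction type is the Moore–Liebeskind ring expansion of squarate-derived 4-alkenyl(aryl)-4-hydroxycyclobutenones to hydroquinones and quinones. The only ring closed is the six-membered quinone ring, by 6π-electrocyclization, so the four-membered ring grows by the two alkene carbons. The single new stereocentre (C-6 of 16) is transient and is destroyed on aromatization, so no stereocontrol is needed. The selectivity required is torquoselectivity, secured by the carbinol OH donor rotating outward so that the alkenyl group turns inward beside the ketene; regiochemistry needs no control because both alkene carbons carry prenyl and OMe/OAr sit on adjacent ring carbons.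

Step 9
Reactants: 18 bis-TBS quinone
Product: 19 atrovirinone, methyl 2,4-dihydroxy-6-{[2-methoxy-4,5-bis(3-methylbut-2-en-1-yl)-3,6-dioxocyclohexa-1,4-dien-1-yl]oxy}benzoate
Conditions: HF·pyridine, pyridine, THF, 0 °C → rt (polypropylene vessel)
Reagents that add atoms: none
Why: Fluoride-driven cleavage of the two aryl silyl ethers (Si–F bond formation) under weakly acidic, non-nucleophilic conditions should leave the quinone, its vinylogous ester groups, the methyl ester and the prenyl alkenes untouched.

## Compound list

1 | squaric acid (3,4-dihydroxycyclobut-3-ene-1,2-dione) | OC1=C(O)C(=O)C1=O | starting material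
2 | squaryl dichloride (3,4-dichlorocyclobut-3-ene-1,2-dione) | ClC1=C(Cl)C(=O)C1=O | intermediate
3 | 3-chloro-4-methoxycyclobut-3-ene-1,2-dione | COC1=C(Cl)C(=O)C1=O | intermediate
4 | methyl 2,4,6-trihydroxybenzoate | COC(=O)c1c(O)cc(O)cc1O | starting material
5 | methyl 2,4-bis[(tert-butyldimethylsilyl)oxy]-6-hydroxybenzoate | COC(=O)c1c(O[Si](C)(C)C(C)(C)C)cc(O[Si](C)(C)C(C)(C)C)cc1O | intermediate
6 | methyl 2,4-bis[(tert-butyldimethylsilyl)oxy]-6-[(2-methoxy-3,4-dioxocyclobut-1-en-1-yl)oxy]benzoate | COC(=O)c1c(O[Si](C)(C)C(C)(C)C)cc(O[Si](C)(C)C(C)(C)C)cc1OC1=C(OC)C(=O)C1=O | intermediate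
7 | acetylene | C#C | starting material
8 | prenyl bromide (1-bromo-3-methylbut-2-ene) | CC(C)=CCBr | starting material
9 | bis(bromomagnesio)acetylene | Br[Mg]C#C[Mg]Br | intermediate (not isolated)
10 | 2,9-dimethyldeca-2,8-dien-5-yne | CC(C)=CCC#CCC=C(C)C | intermediate
11 | chlorobis(cyclopentadienyl)[(5E)-2,9-dimethyldeca-2,5,8-trien-5-yl]zirconium (Zr cis to the vinylic H; Cp drawn σ-bonded) | CC(C)=CC/C(=C\CC=C(C)C)[Zr](Cl)(C1C=CC=C1)C1C=CC=C1 | intermediate (not isolated)
12 | (5E)-5-iodo-2,9-dimethyldeca-2,5,8-triene (I cis to the vinylic H) | CC(C)=CC/C(I)=C\CC=C(C)C | intermediate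
13 | [(5Z)-2,9-dimethyldeca-2,5,8-trien-5-yl]lithium (Li cis to the vinylic H, same geometry as 12) | [Li]/C(CC=C(C)C)=C/CC=C(C)C | intermediate (not isolated)
14 | racemic methyl 2,4-bis[(tert-butyldimethylsilyl)oxy]-6-({3-[(5E)-2,9-dimethyldeca-2,5,8-trien-5-yl]-3-hydroxy-2-methoxy-4-oxocyclobut-1-en-1-yl}oxy)benzoate | COC(=O)c1c(O[Si](C)(C)C(C)(C)C)cc(O[Si](C)(C)C(C)(C)C)cc1OC1=C(OC)C(O)(/C(CC=C(C)C)=C/CC=C(C)C)C1=O | intermediate
15 | methyl 2,4-bis[(tert-butyldimethylsilyl)oxy]-6-{[(3Z,5E)-4-hydroxy-3-methoxy-9-methyl-5-(3-methylbut-2-en-1-yl)-1-oxodeca-1,3,5,8-tetraen-2-yl]oxy}benzoate (dienylketene) | COC(=O)c1c(O[Si](C)(C)C(C)(C)C)cc(O[Si](C)(C)C(C)(C)C)cc1OC(=C=O)/C(OC)=C(/O)\C(CC=C(C)C)=C\CC=C(C)C | intermediate (not isolated)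
16 | racemic methyl 2,4-bis[(tert-butyldimethylsilyl)oxy]-6-{[3-hydroxy-2-methoxy-4,5-bis(3-methylbut-2-en-1-yl)-6-oxocyclohexa-1,3-dien-1-yl]oxy}benzoate | COC(=O)c1c(O[Si](C)(C)C(C)(C)C)cc(O[Si](C)(C)C(C)(C)C)cc1OC1=C(OC)C(O)=C(CC=C(C)C)C(CC=C(C)C)C1=O | intermediate (not isolated)
17 | methyl 2,4-bis[(tert-butyldimethylsilyl)oxy]-6-[2,5-dihydroxy-6-methoxy-3,4-bis(3-methylbut-2-en-1-yl)phenoxy]benzoate | COC(=O)c1c(O[Si](C)(C)C(C)(C)C)cc(O[Si](C)(C)C(C)(C)C)cc1Oc1c(OC)c(O)c(CC=C(C)C)c(CC=C(C)C)c1O | intermediate (not isolated)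
18 | methyl 2,4-bis[(tert-butyldimethylsilyl)oxy]-6-{[2-methoxy-4,5-bis(3-methylbut-2-en-1-yl)-3,6-dioxocyclohexa-1,4-dien-1-yl]oxy}benzoate | COC(=O)c1c(O[Si](C)(C)C(C)(C)C)cc(O[Si](C)(C)C(C)(C)C)cc1OC1=C(OC)C(=O)C(CC=C(C)C)=C(CC=C(C)C)C1=O | intermediate
19 | atrovirinone, methyl 2,4-dihydroxy-6-{[2-methoxy-4,5-bis(3-methylbut-2-en-1-yl)-3,6-dioxocyclohexa-1,4-dien-1-yl]oxy}benzoate | COC(=O)c1c(O)cc(O)cc1OC1=C(OC)C(=O)C(CC=C(C)C)=C(CC=C(C)C)C1=O | target

## Summary

Total step count: 9. Longest linear sequence: 6 steps (steps 1, 2, 4, 7, 8, 9 from squaric acid).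

**Steps most likely to fail**

Step 7. The alkenyllithium may lose chemoselectivity: addition–elimination at the aryloxy-bearing ring carbon with expulsion of the phenoxide, attack at silicon, or proton transfer from its own doubly allylic CH2. The fallback avoids the organolithium altogether and sets out from 6 and 10. Squarate 6 is treated with ClCo(PPh3)3 (benzene, rt), which should insert into the CO–CO bond to give the chlorobis(triphenylphosphine) maleoylcobalt complex F1. Ligand exchange with dimethylglyoxime in pyridine should give the more reactive chloro(dimethylglyoxime)(pyridine) maleoylcobalt complex F2. Heating F2 with alkyne 10 (CoCl2·6H2O, ClCH2CH2Cl, 80 °C) should give the quinone directly by alkyne insertion and reductive elimination (maleoylcobalt–alkyne quinone synthesis). This is a metal-mediated 4→6 ring expansion that needs no regiocontrol because 10 is symmetrical, and it comes back to the route at 18.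

Step 8. The ketene may be diverted before the 6π closure, by capture by the tertiary hydroxyl (butenolide formation) or by cleavage of the sensitive carbinol before ring opening. The fallback sets out from 14, which is silylated (TMSCl, imidazole, DMF, 0 °C) to the trimethylsilyl ether F3. Thermolysis of F3 (PhMe, 110 °C) has no free hydroxyl to intercept the ketene and should give the mono-silylated hydroquinone F4 by the same 4π/6π sequence followed by enolization. Oxidative desilylation of F4 with CAN (MeCN–H2O, 0 °C) should then give the quinone, coming back to the route at 18.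

Step 9. The electrophilic aryloxyquinone may degrade during desilylation, by addition–elimination of fluoride or liberated phenoxide with loss of the aryloxy group. The fallback sets out from 18 and takes the quinone out of play by redox protection. Reduction with aqueous Na2S2O4 (Et2O–H2O) gives hydroquinone 17, here isolated. Desilylation of 17 with HF·pyridine (THF, 0 °C) gives the tetraphenol hydroquinone F5, which is no longer electrophilic. Re-oxidation of F5 with Ag2O (Et2O, rt) comes back to the route at 19.

## Further compounds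

F1 | step 7 | chlorobis(triphenylphosphine) maleoylcobalt(III) complex of 6 (cobaltacyclopentenedione, drawn with formal charges) | COC(=O)c1c(O[Si](C)(C)C(C)(C)C)cc(O[Si](C)(C)C(C)(C)C)cc1OC1=C(OC)C(=O)[Co-2](Cl)([P+](c2ccccc2)(c2ccccc2)c2ccccc2)([P+](c2ccccc2)(c2ccccc2)c2ccccc2)C1=O
F2 | step 7 | chloro(dimethylglyoxime)(pyridine) maleoylcobalt(III) complex of 6 (drawn with formal charges) | COC(=O)c1c(O[Si](C)(C)C(C)(C)C)cc(O[Si](C)(C)C(C)(C)C)cc1OC1=C(OC)C(=O)[Co-3]2(Cl)([n+]3ccccc3)([N+](O)=C(C)C(C)=[N+]2O)C1=O
F3 | step 8 | racemic trimethylsilyl ether of 14, methyl 2,4-bis[(tert-butyldimethylsilyl)oxy]-6-({3-[(5E)-2,9-dimethyldeca-2,5,8-trien-5-yl]-2-methoxy-4-oxo-3-[(trimethylsilyl)oxy]cyclobut-1-en-1-yl}oxy)benzoate | COC(=O)c1c(O[Si](C)(C)C(C)(C)C)cc(O[Si](C)(C)C(C)(C)C)cc1OC1=C(OC)C(O[Si](C)(C)C)(/C(CC=C(C)C)=C/CC=C(C)C)C1=O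
F4 | step 8 | methyl 2,4-bis[(tert-butyldimethylsilyl)oxy]-6-{2-hydroxy-6-methoxy-3,4-bis(3-methylbut-2-en-1-yl)-5-[(trimethylsilyl)oxy]phenoxy}benzoate | COC(=O)c1c(O[Si](C)(C)C(C)(C)C)cc(O[Si](C)(C)C(C)(C)C)cc1Oc1c(OC)c(O[Si](C)(C)C)c(CC=C(C)C)c(CC=C(C)C)c1O
F5 | step 9 | methyl 2-[2,5-dihydroxy-6-methoxy-3,4-bis(3-methylbut-2-en-1-yl)phenoxy]-4,6-dihydroxybenzoate | COC(=O)c1c(O)cc(O)cc1Oc1c(OC)c(O)c(CC=C(C)C)c(CC=C(C)C)c1O
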